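## The problem

The target is a 2-arylbenzofuran with no stereocentre (benzofuran numbering O1, C2, C3, C3a, C4–C7, C7a; the benzo part is ring A, the pendant aryl ring is ring B, numbered C1'–C6' from its bond to C2), so the task is one of regiochemistry and functional-group tolerance. Ring A is a masked phloroglucinol: O1 on C7a and the hydroxyls on C4 and C6 are mutually meta, C5 carries hydrogen, and C7, wedged between O1 and the C6 hydroxyl, carries a tertiary 1,1-dimethylallyl (2-methylbut-3-en-2-yl) group. Any late C-alkylation of a 4,6-dioxygenated benzofuran would have to tell C7 from the electronically similar C5 while forging a quaternary benzylic carbon. Ring B is 1,2,3,5-tetrasubstituted with four different groups (the bond to C2, prenyl on C2', a methyl ether on C3', a free hydroxyl on C5'), so three hydroxyls must end free beside one methyl ether, and no ether cleavage may be used that cannot tell a protecting group from that methyl. The two isolated olefins exclude hydrogenolysis, the 1,1-dimethylallyl group closes onto a free C6 hydroxyl under protic or Lewis acid, and the electron-rich furan and ring A are attacked by oxidants and by electrophiles such as formaldehyde from acetal protecting groups. Stereocentres arise only in intermediates (the α-carbon of acid 14, the ring carbon of cyclobutenone 21, C3a of dienone 23); they are racemic and are erased again. The enabling feature is the alternation round ring A: C7a (O1), C6 (OH) and C4 (OH) alternate with C7 (tertiary alkyl), C5 (H) and C3a, which maps atom for atom onto a furan C2=C3 bond (C7a, C3a), a ketene (carbonyl carbon to C4, α-carbon to C7) and a terminal ynol ether (oxygenated carbon to C6, CH to C5).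

## Retrosynthesis

**25 to 24.** The last cut removes two O–Si bonds, at the C6 and C5' oxygens. The C6 oxygen arrives silylated from the ynol ether, and the same silyl group is put on ring B at the outset, so one fluoride treatment frees both. This avoids any acidic, reductive or oxidative final step. The precursor 24 is the target with its two least hindered problems (air sensitivity, acidity) masked.

**24 to 16 and 20.** Three bonds of ring A are cut at once: C4–C5, C6–C7 and C3a–C4. Against the neighbouring cuts (O1–C2, or C3a–C4 alone) this one lets each ring A oxygen come from a different component: O1 from the furan, the C4 hydroxyl from the ketene carbonyl, the C6 oxygen from the ynol ether. The tertiary group rides in on the ketene α-carbon, so the C5/C7 question never arises. The precursors are a furylketene 16 with no ring A at all and the two-carbon ynol ether 20. The forward reaction must deliver the correct [2+2] regiochemistry, sufficient reactivity of a fully substituted ketene, and closure onto the furan β-carbon.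

**20 to 17.** The ynol ether is cut at C–O and O–Si back to acetylene 17, through lithium acetylide 18 and lithium ethynolate 19. This is the shortest access to the parent silyl ynol ether; it asks for oxygen transfer to an acetylide and for O- rather than C-silylation, which a bulky silyl group favours.

**16 to 14.** The ketene is the dehydration product of acid 14, reached through acid chloride 15. The α-hydrogen of 15 is activated by both the acyl chloride and the furan. The forward step must generate the chloride without free HCl, which would add to the prenyl olefin.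

**14 to 10.** The bond between the future C7 and the quaternary carbon of the dimethylallyl group is cut by a [3,3] shift, leading to prenyl ester 10. Direct alkylation of an arylacetate enolate with a tertiary electrophile is not possible, and SN2' attack on prenyl bromide 3 would give mixtures. The sigmatropic route delivers the reverse-prenyl group regiospecifically.

**10 to 8 and 9.** The prenyl ester is cut at the acyl–oxygen bond to methyl ester 8 and prenol 9. The allylic ester is introduced only after the palladium step, because it would ionise with zerovalent palladium. Exchange under neutral titanate catalysis avoids the hydroxide that would endanger the aryl silyl ether.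

**8 to 6 and 7.** The C2–C1' biaryl bond is cut to ring B bromide 6 and methyl 2-furylacetate 7. Ester 7 has only one free furan α-position, so C–H arylation there needs no pre-functionalised furan and saves two steps over a boronate coupling.

**6 to 2 and 3, and 2 to 1.** The C2'–CH2 bond is cut to silyl ether 2 and prenyl bromide 3, via aryllithium 4 and arylcopper 5. In 2 the hydrogen between bromine and methoxy is the most acidic, and the bulky, non-coordinating silyloxy group shields the other two. Phenol 1 already has the OH/OMe differentiation and the bromine that becomes the biaryl bond.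

## Roads not taken

**Alternative 1:** The cut is O1–C2. The (E)-2-hydroxystilbene A1, whose ring A already carries the 1,1-dimethylallyl group, two methoxymethyl ethers and one free phenol, would be oxidised with PhI(OAc)2 in acetonitrile. The free phenolic oxygen bonds to the olefinic carbon bearing ring B and the furan closes to A2.
- Merits: the two aryl halves are made separately and joined late, the oxidative cyclisation of 2-hydroxystilbenes to 2-arylbenzofurans is an established reaction, and only one ring is formed.
- Weak points: A1 needs a pentasubstituted phloroglucinol with three differentiated oxygens and the tertiary allyl group on one specific carbon, which is the C5/C7 ambiguity moved to an earlier stage. The hypervalent iodine oxidant meets an electron-rich phenol that has a vinyl group in the ortho substituent able to trap the activated phenol, and a ring prone to dearomatisation. The acetal ethers must be removed with acid, which threatens the dimethylallyl/C6-hydroxyl pair and releases formaldehyde next to nucleophilic C5.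
- Comparison: Alternative 1 is ahead in convergence and in the precedent of its key step on this ring system. The chosen plan sets against this a ring A pattern fixed by construction, no oxidant near the phloroglucinol, and a fluoride-only end.

**Alternative 2:** The cut is C1'–C6' of ring B. The masked triketone A3 (a benzofuran-2-yl ketone at C1', prenyl on C2', C3' as methyl enol ether, C5' ketone, C6' methyl) would be doubly deprotonated with lithium diisopropylamide. C6' adds to the C1' carbonyl and loss of water aromatises ring B to A4.
- Merits: the prenyl position and the OMe/OH distinction of ring B are fixed in an open chain, and the key step needs only a standard amide base and no unstable reagent, which is an advantage over ynol ether 20.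
- Weak points: it builds the easy ring. Ring B is available as bromide 6 in two steps, whereas ring A, with its unresolved C7 problem, must be complete beforehand. The most acidic proton of A3 is on C2', and its removal turns the C1' carbonyl into an enolate and so deactivates the electrophile. The enol ether must be E for closure, O-cyclisation to a pyranone competes, and the acetals again need acid.
- Comparison: the chosen plan puts its ring-forming step on the difficult ring and is shorter.

**Alternative 3:** The cut is C3a–C4 alone. Acid 14 of the chosen route would be converted into its acyl Meldrum's acid A5. Heating in toluene expels acetone and CO2 to give acylketene A6, whose ketene carbon (C4) is attacked by the furan β-carbon (C3a), and enolisation gives A7 with the free 4,6-diol.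
- Merits: it shares every step up to 14, needs neither ynol ether 20 nor hindered ketene 16, is one step shorter, and also fixes the oxygen pattern by construction. In step count and reagent simplicity it is better than the chosen plan.
- Weak points: the closure is an electrophilic acylation that depends on the nucleophilicity of a furan β-carbon in an aryl-conjugated furan. It must outrun dimerisation of A6 and trapping by adventitious nucleophiles. A7 appears unprotected at 110 °C as an oxidisable phloroglucinol-type diol.
- Comparison: the chosen plan sets against the extra step a ring closure that is pericyclic, hence independent of furan nucleophilicity and driven by aromatisation, and a C6 oxygen that stays protected until the last, cold step. Because it branches from 14, this road is kept as the fallback for the key step.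

Key step: step 8

Abbreviations in names: TIPS = tri(propan-2-yl)silyl; ArB = 3-methoxy-2-(3-methylbut-2-en-1-yl)-5-(TIPS-oxy)phenyl (ring B).

Assumption: the fully substituted ketene 16, like other hindered aryl(alkyl)ketenes, is taken to be persistent enough to be freed from the ammonium salt by filtration and used as a toluene solution under argon.

## Route

Step 1
Reactants: 1 3-bromo-5-methoxyphenol
Product: 2 (3-bromo-5-methoxyphenoxy)tri(propan-2-yl)silane
Conditions: i-Pr3SiCl, imidazole, DMF, 23 °C
Reagents that add atoms: chlorotri(propan-2-yl)silane, CC(C)[Si](Cl)(C(C)C)C(C)C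
Why: Routine silylation of a phenol; the bulky, non-coordinating silyl ether is needed as a blocking group in step 2 and is the group that fluoride removes at the end.

Step 2
Reactants: 2 (3-bromo-5-methoxyphenoxy)tri(propan-2-yl)silane; 3 1-bromo-3-methylbut-2-ene (prenyl bromide)
Product: 6 [3-bromo-5-methoxy-4-(3-methylbut-2-en-1-yl)phenoxy]tri(propan-2-yl)silane, via aryllithium 4 (not isolated), via arylcopper 5 (not isolated)
Conditions: LiN(i-Pr)2, THF, −78 °C; CuBr·SMe2, −78 °C; 3, −78 → 0 °C
Reagents that add atoms: none
Why: Directed ortho-lithiation: the hydrogen between Br and OMe is the most acidic (inductive effect of bromine, coordination by methoxy), as in the 2-lithiation of 3-bromoanisole by lithium amides, while the two hydrogens next to the silyloxy group are shielded. Transmetalation to the arylcopper suppresses loss of LiBr and favours α-attack on prenyl bromide (copper-mediated allylation).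

Step 3
Reactants: 6 [3-bromo-5-methoxy-4-(3-methylbut-2-en-1-yl)phenoxy]tri(propan-2-yl)silane; 7 methyl 2-(furan-2-yl)acetate
Product: 8 methyl 2-(5-ArB-furan-2-yl)acetate
Conditions: Pd(OAc)2 (5 mol%), PCy3·HBF4 (10 mol%), t-BuCO2H (30 mol%), K2CO3, DMA, 100 °C (7 in excess)
Reagents that add atoms: none
Why: Palladium-catalysed direct C–H arylation of a 2-substituted furan at its only free α-position by carboxylate-assisted concerted metalation–deprotonation. The pivalate/carbonate system is too weak to enolise the ester, and the ortho-prenyl olefin has no favourable Heck closure.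

Step 4
Reactants: 8 methyl 2-(5-ArB-furan-2-yl)acetate; 9 3-methylbut-2-en-1-ol (prenol)
Product: 10 3-methylbut-2-en-1-yl 2-(5-ArB-furan-2-yl)acetate
Conditions: Ti(OiPr)4 (10 mol%), 9 (excess), toluene, 110 °C, MeOH removed (4 Å sieves)
Reagents that add atoms: none
Why: Titanate-catalysed transesterification is neutral and is driven by removal of methanol, so the aryl silyl ether, which hydroxide would endanger, is untouched.

Step 5
Reactants: 10 3-methylbut-2-en-1-yl 2-(5-ArB-furan-2-yl)acetate
Product: 14 2-(5-ArB-furan-2-yl)-3,3-dimethylpent-4-enoic acid (racemic), via lithium enolate 11 (not isolated), via silyl ketene acetal 12 (not isolated), via trimethylsilyl ester 13 (not isolated)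
Conditions: LiN(i-Pr)2, THF, −78 °C; Me3SiCl, −78 → 65 °C; 1 M HCl, 0 °C
Reagents that add atoms: none
Why: Ireland–Claisen rearrangement: the O-silylated enolate undergoes a [3,3] shift that joins the α-carbon to the dimethyl-substituted allyl terminus, giving the 1,1-dimethylallyl group regiospecifically. The new stereocentre is formed racemic and is erased in step 6; brief dilute acid cleaves only the silyl ester.

Step 6
Reactants: 14 2-(5-ArB-furan-2-yl)-3,3-dimethylpent-4-enoic acid (racemic)
Product: 16 2-(5-ArB-furan-2-yl)-3,3-dimethylpenta-1,4-dien-1-one (the ketene), via acid chloride 15 (not isolated)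
Conditions: Me2C=C(Cl)NMe2, toluene, 0 → 23 °C; Et3N, 23 → 60 °C; filtration under Ar
Reagents that add atoms: none
Why: The α-chloroenamine converts the acid into its chloride without releasing HCl, sparing the prenyl olefin and the furan. Triethylamine then removes the α-hydrogen, activated by acyl chloride and furan, in the standard dehydrochlorination route to aryl(alkyl)ketenes; the fully substituted ketene is too hindered to dimerise.

Step 7
Reactants: 17 ethyne (acetylene)
Product: 20 (ethynyloxy)tri(propan-2-yl)silane (triisopropylsilyloxyacetylene), via lithium acetylide 18 (not isolated), via lithium ethynolate 19 (not isolated)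
Conditions: n-BuLi, THF, −78 °C (17 in excess); t-BuOOLi (from t-BuOOH, LiN(SiMe3)2), −78 → −10 °C; i-Pr3SiOTf, −78 → 0 °C
Reagents that add atoms: tert-butyl hydroperoxide, CC(C)(C)OO; tri(propan-2-yl)silyl trifluoromethanesulfonate, CC(C)[Si](OS(=O)(=O)C(F)(F)F)(C(C)C)C(C)C
Why: Lithium acetylides are oxidised to lithium ynolates by electrophilic oxygen transfer from lithium tert-butyl peroxide, and bulky silyl triflates silylate ynolates on oxygen, the triisopropylsilyl group being the one that makes ynol ethers isolable. The method for 1-alkynes is applied here to the parent acetylide, kept under excess acetylene to suppress disproportionation.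

Step 8
Reactants: 16 2-(5-ArB-furan-2-yl)-3,3-dimethylpenta-1,4-dien-1-one; 20 (ethynyloxy)tri(propan-2-yl)silane
Product: 24 2-ArB-7-(2-methylbut-3-en-2-yl)-6-(TIPS-oxy)-1-benzofuran-4-ol, via cyclobutenone 21 (not isolated), via dienylketene 22 (not isolated), via dienone 23 (not isolated)
Conditions: toluene, 23 → 80 °C, then 110 °C, Ar (20 in excess)
Reagents that add atoms: none
Why: The unsubstituted, nucleophilic carbon of ynol ether 20 bonds to the ketene carbonyl carbon and the silyloxy carbon to the ketene α-carbon ([2+2] cycloaddition), giving the 4,4-disubstituted 3-silyloxycyclobutenone 21 with C4–C5 and C6–C7 in place. On further heating 21 opens by four-electron conrotatory electrocyclic ring opening to dienylketene 22, and the isomer with the furan cis to the ketenyl carbon closes ring A by six-electron disrotatory electrocyclisation onto the furan β-carbon (C3a–C4), giving dienone 23, which tautomerises to phenol 24; the unproductive isomer can return to 21 and is funnelled through. The closest known reaction is the Danheiser benzannulation of vinyl-, aryl- and heteroarylketenes with siloxyalkynes to resorcinol monosilyl ethers. No stereocentre remains in 24, since those of 21 and 23 are lost on ring opening and tautomerisation. The [2+2] regiochemistry is secured by the polarisation of the ynol ether, chemoselectivity over the two isolated olefins by the far higher ketenophilicity of the electron-rich alkyne, and the site of closure by the fact that the furan offers only one carbon next to the ketene-bearing one. Staged heating consumes the ketene before any phenol appears, so O-acylation of 24 by 16 should not compete.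

Step 9
Reactants: 24 2-ArB-7-(2-methylbut-3-en-2-yl)-6-(TIPS-oxy)-1-benzofuran-4-ol
Product: 25 2-[5-hydroxy-3-methoxy-2-(3-methylbut-2-en-1-yl)phenyl]-7-(2-methylbut-3-en-2-yl)-1-benzofuran-4,6-diol (the target)
Conditions: Bu4NF, AcOH, THF, 0 → 23 °C, Ar
Reagents that add atoms: none
Why: Fluoride cleaves both aryl silyl ethers (phenoxide leaving groups). The acetic acid buffer keeps the triphenol from phenoxide autoxidation and is far too weak to cyclise the dimethylallyl group onto the C6 hydroxyl.

## Compound list

1 | 3-bromo-5-methoxyphenol | COc1cc(O)cc(Br)c1 | starting material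
2 | (3-bromo-5-methoxyphenoxy)tri(propan-2-yl)silane | COc1cc(Br)cc(O[Si](C(C)C)(C(C)C)C(C)C)c1 | intermediate
3 | 1-bromo-3-methylbut-2-ene (prenyl bromide) | CC(C)=CCBr | starting material
4 | [2-bromo-6-methoxy-4-(TIPS-oxy)phenyl]lithium | [Li]c1c(Br)cc(O[Si](C(C)C)(C(C)C)C(C)C)cc1OC | intermediate
5 | [2-bromo-6-methoxy-4-(TIPS-oxy)phenyl]copper | [Cu]c1c(Br)cc(O[Si](C(C)C)(C(C)C)C(C)C)cc1OC | intermediate
6 | [3-bromo-5-methoxy-4-(3-methylbut-2-en-1-yl)phenoxy]tri(propan-2-yl)silane | COc1cc(O[Si](C(C)C)(C(C)C)C(C)C)cc(Br)c1CC=C(C)C | intermediate
7 | methyl 2-(furan-2-yl)acetate | COC(=O)Cc1ccco1 | starting material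
8 | methyl 2-{5-[3-methoxy-2-(3-methylbut-2-en-1-yl)-5-(TIPS-oxy)phenyl]furan-2-yl}acetate | COC(=O)Cc1ccc(-c2cc(O[Si](C(C)C)(C(C)C)C(C)C)cc(OC)c2CC=C(C)C)o1 | intermediate
9 | 3-methylbut-2-en-1-ol (prenol) | CC(C)=CCO | starting material
10 | 3-methylbut-2-en-1-yl 2-{5-[3-methoxy-2-(3-methylbut-2-en-1-yl)-5-(TIPS-oxy)phenyl]furan-2-yl}acetate | CC(C)=CCOC(=O)Cc1ccc(-c2cc(O[Si](C(C)C)(C(C)C)C(C)C)cc(OC)c2CC=C(C)C)o1 | intermediate
11 | lithium enolate of 10 (enolate geometry without consequence) | CC(C)=CCOC(O[Li])=Cc1ccc(-c2cc(O[Si](C(C)C)(C(C)C)C(C)C)cc(OC)c2CC=C(C)C)o1 | intermediate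
12 | trimethylsilyl ketene acetal of 10 (geometry without consequence) | CC(C)=CCOC(O[Si](C)(C)C)=Cc1ccc(-c2cc(O[Si](C(C)C)(C(C)C)C(C)C)cc(OC)c2CC=C(C)C)o1 | intermediate
13 | trimethylsilyl 2-{5-[3-methoxy-2-(3-methylbut-2-en-1-yl)-5-(TIPS-oxy)phenyl]furan-2-yl}-3,3-dimethylpent-4-enoate (racemic) | C=CC(C)(C)C(C(=O)O[Si](C)(C)C)c1ccc(-c2cc(O[Si](C(C)C)(C(C)C)C(C)C)cc(OC)c2CC=C(C)C)o1 | intermediate
14 | 2-{5-[3-methoxy-2-(3-methylbut-2-en-1-yl)-5-(TIPS-oxy)phenyl]furan-2-yl}-3,3-dimethylpent-4-enoic acid (racemic) | C=CC(C)(C)C(C(=O)O)c1ccc(-c2cc(O[Si](C(C)C)(C(C)C)C(C)C)cc(OC)c2CC=C(C)C)o1 | intermediate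
15 | 2-{5-[3-methoxy-2-(3-methylbut-2-en-1-yl)-5-(TIPS-oxy)phenyl]furan-2-yl}-3,3-dimethylpent-4-enoyl chloride (racemic) | C=CC(C)(C)C(C(=O)Cl)c1ccc(-c2cc(O[Si](C(C)C)(C(C)C)C(C)C)cc(OC)c2CC=C(C)C)o1 | intermediate
16 | 2-{5-[3-methoxy-2-(3-methylbut-2-en-1-yl)-5-(TIPS-oxy)phenyl]furan-2-yl}-3,3-dimethylpenta-1,4-dien-1-one (furyl(1,1-dimethylallyl)ketene) | O=C=C(c1ccc(-c2cc(O[Si](C(C)C)(C(C)C)C(C)C)cc(OC)c2CC=C(C)C)o1)C(C)(C)C=C | intermediate
17 | ethyne (acetylene) | C#C | starting material
18 | ethynyllithium (lithium acetylide) | [Li]C#C | intermediate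
19 | lithium ethynolate | [Li+].[O-]C#C | intermediate
20 | (ethynyloxy)tri(propan-2-yl)silane (triisopropylsilyloxyacetylene) | C#CO[Si](C(C)C)(C(C)C)C(C)C | intermediate
21 | 4-{5-[3-methoxy-2-(3-methylbut-2-en-1-yl)-5-(TIPS-oxy)phenyl]furan-2-yl}-4-(2-methylbut-3-en-2-yl)-3-(TIPS-oxy)cyclobut-2-en-1-one (racemic) | O=C1C=C(O[Si](C(C)C)(C(C)C)C(C)C)C1(C(C)(C)C=C)c1ccc(-c2cc(O[Si](C(C)C)(C(C)C)C(C)C)cc(OC)c2CC=C(C)C)o1 | intermediate
22 | 4-{5-[3-methoxy-2-(3-methylbut-2-en-1-yl)-5-(TIPS-oxy)phenyl]furan-2-yl}-5,5-dimethyl-3-(TIPS-oxy)hepta-1,3,6-trien-1-one, isomer with the furyl group cis to the ketenyl carbon | O=C=C/C(O[Si](C(C)C)(C(C)C)C(C)C)=C(/C(C)(C)C=C)c1ccc(-c2cc(O[Si](C(C)C)(C(C)C)C(C)C)cc(OC)c2CC=C(C)C)o1 | intermediate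
23 | 2-[3-methoxy-2-(3-methylbut-2-en-1-yl)-5-(TIPS-oxy)phenyl]-7-(2-methylbut-3-en-2-yl)-6-(TIPS-oxy)-3aH-1-benzofuran-4-one (racemic at C3a) | O=C1C=C(O[Si](C(C)C)(C(C)C)C(C)C)C(C(C)(C)C=C)=C2OC(c3cc(O[Si](C(C)C)(C(C)C)C(C)C)cc(OC)c3CC=C(C)C)=CC12 | intermediate
24 | 2-[3-methoxy-2-(3-methylbut-2-en-1-yl)-5-(TIPS-oxy)phenyl]-7-(2-methylbut-3-en-2-yl)-6-(TIPS-oxy)-1-benzofuran-4-ol | C=CC(C)(C)c1c(O[Si](C(C)C)(C(C)C)C(C)C)cc(O)c2cc(-c3cc(O[Si](C(C)C)(C(C)C)C(C)C)cc(OC)c3CC=C(C)C)oc12 | intermediate
25 | 2-[5-hydroxy-3-methoxy-2-(3-methylbut-2-en-1-yl)phenyl]-7-(2-methylbut-3-en-2-yl)-1-benzofuran-4,6-diol (no stereocentre) | C=CC(C)(C)c1c(O)cc(O)c2cc(-c3cc(O)cc(OC)c3CC=C(C)C)oc12 | target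

## Step count and risks

Total step count: 9. Longest linear sequence: 8 steps (steps 1–6, 8 and 9, from 1); step 7 is a one-step side branch.

**Step 8 (key step).** The cycloaddition between the fully substituted ketene and the bulky ynol ether may be slower than thermal 1,3-silyl migration or oligomerisation of the ynol ether. After cycloaddition, ring opening may favour the unproductive olefin geometry, or a [3,3] shift of the dimethylallyl group within the cyclobutenone may compete. The dehydrochlorination that feeds the step (step 6) may also lag, because the α-hydrogen sits next to a quaternary carbon.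
Fallback: it sets out from acid 14 and avoids both the ketene and the ynol ether. Acid 14 is condensed with Meldrum's acid (DCC, DMAP, CH2Cl2) to the acyl Meldrum's acid F1 (the same compound as A5). Heating F1 in toluene at 110 °C should expel acetone and CO2 to give the acylketene F2 (the same compound as A6), which acylates the furan β-carbon and enolises to the 5'-TIPS ether of the target F3 (the same compound as A7). Bu4NF/AcOH then gives 25, where the fallback rejoins the route.

**Step 7.** Monolithium acetylide may disproportionate to Li2C2 before oxygen transfer, silylation may occur partly on carbon, and the small, acid-labile product may be lost on isolation.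
Fallback: it sets out from ketene 16 and dispenses with 20. Commercial ethoxyacetylene, a smaller and thermally robust ketenophile, is added to 16 at 0–23 °C to give the 3-ethoxycyclobutenone F4. Mild hydrolysis of this vinylogous ester (1 M HCl, THF) gives the cyclobutane-1,3-dione F5. Its two carbonyl groups are equivalent, so silylation (i-Pr3SiOTf, Et3N, CH2Cl2, −78 °C) can give only cyclobutenone 21, where the fallback rejoins the route; heating in toluene leads on to 24.

**Step 2.** Allylation of the hindered arylcopper may be slow and partly γ-selective, and any aryllithium left untransmetalated may lose LiBr on warming (aryne formation).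
Fallback: it sets out from 2 by the same lithiation and transmetalation. Arylcopper 5 is quenched with allyl bromide, which is more reactive and has no α/γ ambiguity, to give [3-bromo-5-methoxy-4-(prop-2-en-1-yl)phenoxy]tri(propan-2-yl)silane F6. Olefin cross-metathesis of F6 with 2-methylbut-2-ene (second-generation Grubbs catalyst, CH2Cl2, 40 °C) converts the allyl into the prenyl group and returns to 6.

**Step 3.** Oxidative addition of the electron-rich, ortho-substituted bromide may be slow at a temperature at which carbonate and pivalate begin to cleave the aryl silyl ether, and α-arylation of the ester may intrude.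
Fallback: a two-component cross-coupling replaces the C–H activation. Bromide 6 is borylated (bis(pinacolato)diboron, PdCl2(dppf), KOAc, dioxane, 80 °C) to the arylboronic ester F7. Ester 7 is brominated at its free α-position (N-bromosuccinimide, DMF, 0 °C) to methyl 2-(5-bromofuran-2-yl)acetate F8. Suzuki–Miyaura coupling of F7 and F8 (Pd(PPh3)4, K3PO4, dioxane/water, 60 °C) returns to 8.

## Further compounds

F1 | step 8 | 5-(1-hydroxy-2-{5-[3-methoxy-2-(3-methylbut-2-en-1-yl)-5-(TIPS-oxy)phenyl]furan-2-yl}-3,3-dimethylpent-4-en-1-ylidene)-2,2-dimethyl-1,3-dioxane-4,6-dione (acyl Meldrum's acid, racemic) | C=CC(C)(C)C(C(O)=C1C(=O)OC(C)(C)OC1=O)c1ccc(-c2cc(O[Si](C(C)C)(C(C)C)C(C)C)cc(OC)c2CC=C(C)C)o1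
F2 | step 8 | 4-{5-[3-methoxy-2-(3-methylbut-2-en-1-yl)-5-(TIPS-oxy)phenyl]furan-2-yl}-5,5-dimethylhepta-1,6-diene-1,3-dione (acylketene, racemic) | C=CC(C)(C)C(C(=O)C=C=O)c1ccc(-c2cc(O[Si](C(C)C)(C(C)C)C(C)C)cc(OC)c2CC=C(C)C)o1
F3 | step 8 | 2-[3-methoxy-2-(3-methylbut-2-en-1-yl)-5-(TIPS-oxy)phenyl]-7-(2-methylbut-3-en-2-yl)-1-benzofuran-4,6-diol (5'-TIPS ether of the target) | C=CC(C)(C)c1c(O)cc(O)c2cc(-c3cc(O[Si](C(C)C)(C(C)C)C(C)C)cc(OC)c3CC=C(C)C)oc12
F4 | step 7 | 3-ethoxy-4-{5-[3-methoxy-2-(3-methylbut-2-en-1-yl)-5-(TIPS-oxy)phenyl]furan-2-yl}-4-(2-methylbut-3-en-2-yl)cyclobut-2-en-1-one (racemic) | CCOC1=CC(=O)C1(C(C)(C)C=C)c1ccc(-c2cc(O[Si](C(C)C)(C(C)C)C(C)C)cc(OC)c2CC=C(C)C)o1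
F5 | step 7 | 2-{5-[3-methoxy-2-(3-methylbut-2-en-1-yl)-5-(TIPS-oxy)phenyl]furan-2-yl}-2-(2-methylbut-3-en-2-yl)cyclobutane-1,3-dione | O=C1CC(=O)C1(C(C)(C)C=C)c1ccc(-c2cc(O[Si](C(C)C)(C(C)C)C(C)C)cc(OC)c2CC=C(C)C)o1
F6 | step 2 | [3-bromo-5-methoxy-4-(prop-2-en-1-yl)phenoxy]tri(propan-2-yl)silane | C=CCc1c(Br)cc(O[Si](C(C)C)(C(C)C)C(C)C)cc1OC
F7 | step 3 | [3-methoxy-4-(3-methylbut-2-en-1-yl)-5-(4,4,5,5-tetramethyl-1,3,2-dioxaborolan-2-yl)phenoxy]tri(propan-2-yl)silane | COc1cc(O[Si](C(C)C)(C(C)C)C(C)C)cc(B2OC(C)(C)C(C)(C)O2)c1CC=C(C)C
F8 | step 3 | methyl 2-(5-bromofuran-2-yl)acetate | COC(=O)Cc1ccc(Br)o1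
A1 | alternative 1 | (E)-2-hydroxystilbene: 2-[(E)-2-{3-methoxy-2-(3-methylbut-2-en-1-yl)-5-(TIPS-oxy)phenyl}ethenyl]-3,5-bis(methoxymethoxy)-6-(2-methylbut-3-en-2-yl)phenol | C=CC(C)(C)c1c(OCOC)cc(OCOC)c(/C=C/c2cc(O[Si](C(C)C)(C(C)C)C(C)C)cc(OC)c2CC=C(C)C)c1O
A2 | alternative 1 | target as its 4,6-bis(methoxymethyl) ether and 5'-TIPS ether | C=CC(C)(C)c1c(OCOC)cc(OCOC)c2cc(-c3cc(O[Si](C(C)C)(C(C)C)C(C)C)cc(OC)c3CC=C(C)C)oc12
A3 | alternative 2 | (E)-1-[4,6-bis(methoxymethoxy)-7-(2-methylbut-3-en-2-yl)-1-benzofuran-2-yl]-3-methoxy-2-(3-methylbut-2-en-1-yl)hex-3-ene-1,5-dione (masked triketone, racemic) | C=CC(C)(C)c1c(OCOC)cc(OCOC)c2cc(C(=O)C(CC=C(C)C)/C(OC)=C\C(C)=O)oc12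
A4 | alternative 2 | target as its 4,6-bis(methoxymethyl) ether with free 5'-hydroxyl | C=CC(C)(C)c1c(OCOC)cc(OCOC)c2cc(-c3cc(O)cc(OC)c3CC=C(C)C)oc12
A5 | alternative 3 | acyl Meldrum's acid derived from acid 14 (racemic) | C=CC(C)(C)C(C(O)=C1C(=O)OC(C)(C)OC1=O)c1ccc(-c2cc(O[Si](C(C)C)(C(C)C)C(C)C)cc(OC)c2CC=C(C)C)o1
A6 | alternative 3 | acylketene formed from A5 (racemic) | C=CC(C)(C)C(C(=O)C=C=O)c1ccc(-c2cc(O[Si](C(C)C)(C(C)C)C(C)C)cc(OC)c2CC=C(C)C)o1
A7 | alternative 3 | target as its 5'-TIPS ether with free 4,6-diol | C=CC(C)(C)c1c(O)cc(O)c2cc(-c3cc(O[Si](C(C)C)(C(C)C)C(C)C)cc(OC)c3CC=C(C)C)oc12
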